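**Retrosynthetic overview**

1. The target is the C6 salicylate of diol 20 (daucane numbering: C1 angular C–CH3, C2/C3 CH2, C4 C(OH)(iPr), C5 ring-fusion CH, C6 CH–O, C7 CH2, C8 =C(CH3), C9 =CH, C10 CH2; β = face of the C1 methyl). The ester C–O bond is made last, from the diol and salicylic acid acetonide.
2. The diol comes from the 4β-hydroxy-6-ketone by hydroxyl-directed reduction. The ketone comes from an oxygen-bridged enone by reductive excision of the bridging oxygen (C5–O as an α-alkoxy ketone, then C9–O as a vinylogous acetate), which leaves H at C5 and the alkene at C8=C9.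
3. Key disconnection: C9–C10 and C1–C5, formed together in an intramolecular [5+2] cycloaddition of a 3-oxidopyrylium with a tethered 1,1-disubstituted alkene. Ring order: furan → pyranone (temporary) → five-membered ring (C1–C5) and seven-membered ring (C5–C10 plus C1) closed in the same step.
4. Feature that allows it: the seven-membered ring has its oxygen at C6 next to ring-fusion C5 and its methyl at C8, so the arc C5–C6(O)–C7–C8(CH3)–C9 is C2–C6 of a 5-methyl-3-oxidopyrylium. C10=C1(CH3) is joined to C5 by C4–C3–C2, the other three atoms of the five-membered ring. The pyrylium oxygen becomes a temporary C5–O–C9 bridge that is removed again.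
5. The pyranone comes from a 4-methyl-2-furyl carbinol (Achmatowicz), made from 3-methylfuran and an α-silyloxy aldehyde. Its single stereocentre (C4) is set by Sharpless epoxidation of 2-isopropylallyl alcohol, and the epoxide is opened by a methallyl Grignard reagent.

Key step: step 9

Remark: the sense of the Sharpless epoxidation is assigned on the assumption that L-(+)-tartrate gives (S)-2-alkylglycidols, so D-(−)-tartrate is used for the (R)-epoxide.

**Route**

Step 1
Reactants: 1 prop-2-yn-1-ol; 2 isopropylmagnesium chloride (iPrMgCl)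
Product: 3 3-methyl-2-methylidenebutan-1-ol
Conditions: iPrMgCl (2.5 equiv), CuI (10 mol %), Et2O/THF, 0 °C → rt; sat. aq NH4Cl
Reagents that add atoms: none
Why: Copper-catalysed anti-carbomagnesiation of the magnesium alkoxide of a propargylic alcohol puts the isopropyl group on the internal alkyne carbon through a five-membered alkoxide chelate, and protonolysis on work-up gives the 2-substituted allylic alcohol; no stereocentre is formed.

Step 2
Reactants: 3 3-methyl-2-methylidenebutan-1-ol
Product: 4 [(2R)-2-(propan-2-yl)oxiran-2-yl]methanol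
Conditions: Ti(OiPr)4 (10 mol %), D-(−)-diisopropyl tartrate (12 mol %), t-BuOOH (2 equiv, isooctane), 4 Å MS, CH2Cl2, −20 °C
Reagents that add atoms: tert-butyl hydroperoxide, CC(C)(C)OO
Why: Katsuki–Sharpless asymmetric epoxidation under the catalytic molecular-sieve protocol (suited to sensitive 2-substituted glycidols); the C4 stereocentre is set by the titanium–tartrate catalyst, D-(−)-tartrate being chosen on the assumption stated in the remark.

Step 3
Reactants: 4 [(2R)-2-(propan-2-yl)oxiran-2-yl]methanol; 5 2-methylallylmagnesium chloride (CH2=C(CH3)CH2MgCl)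
Product: 6 (2R)-5-methyl-2-(propan-2-yl)hex-5-ene-1,2-diol
Conditions: 5 (3 equiv), CuI (10 mol %), THF, −40 → 0 °C; sat. aq NH4Cl
Reagents that add atoms: none
Why: Copper-catalysed SN2 opening of a 2,2-disubstituted oxirane by an allylic Grignard reagent occurs at the unsubstituted CH2 terminus, so the C–O bond at the stereocentre is untouched and the (R) configuration is kept (a Payne rearrangement of this epoxy alcohol is degenerate and cannot erode it).

Step 4
Reactants: 6 (2R)-5-methyl-2-(propan-2-yl)hex-5-ene-1,2-diol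
Product: 7 (2R)-5-methyl-2-(propan-2-yl)-1,2-bis[(triethylsilyl)oxy]hex-5-ene
Conditions: Et3SiOTf (2.5 equiv), 2,6-lutidine (4 equiv), CH2Cl2, −78 → 0 °C
Reagents that add atoms: triethylsilyl trifluoromethanesulfonate, CC[Si](CC)(CC)OS(=O)(=O)C(F)(F)F
Why: A silyl triflate with 2,6-lutidine silylates the primary and the hindered tertiary hydroxyl alike; no stereocentre is touched.

Step 5
Reactants: 7 (2R)-5-methyl-2-(propan-2-yl)-1,2-bis[(triethylsilyl)oxy]hex-5-ene
Product: 8 (2R)-5-methyl-2-(propan-2-yl)-2-[(triethylsilyl)oxy]hex-5-enal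
Conditions: (COCl)2, DMSO, CH2Cl2, −78 → −30 °C; Et3N, −78 °C → rt
Reagents that add atoms: none
Why: Under Swern conditions the activated sulfonium salt cleaves a primary triethylsilyl ether much faster than a tertiary one and the alkoxysulfonium salt collapses to the aldehyde with Et3N (selective oxidative desilylation); the aldehyde has no α-hydrogen, so the stereocentre cannot epimerise.

Step 6
Reactants: 8 (2R)-5-methyl-2-(propan-2-yl)-2-[(triethylsilyl)oxy]hex-5-enal; 9 3-methylfuran
Product: 11 (2R)-5-methyl-1-(4-methylfuran-2-yl)-2-(propan-2-yl)-2-[(triethylsilyl)oxy]hex-5-en-1-ol (both C1 epimers), via 4-methylfuran-2-yllithium 10 (not isolated)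
Conditions: 9 (1.3 equiv), n-BuLi, TMEDA, THF, −78 → 0 °C; then 8, −78 °C; sat. aq NH4Cl at −78 °C
Reagents that add atoms: none
Why: α-Lithiation of 3-methylfuran should occur mainly at the unhindered C5–H (any 2,3-isomer is removed by chromatography), and 1,2-addition to the aldehyde gives the furyl carbinol; the new carbinol centre is formed without control, which is harmless because it becomes the sp2 C2 of the pyrylium in step 9, and the cold quench prevents 1,2-silyl migration.

Step 7
Reactants: 11 (2R)-5-methyl-1-(4-methylfuran-2-yl)-2-(propan-2-yl)-2-[(triethylsilyl)oxy]hex-5-en-1-ol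
Product: 12 2-{(3R)-2,6-dimethyl-3-[(triethylsilyl)oxy]hept-6-en-3-yl}-6-hydroxy-5-methyl-2H-pyran-3(6H)-one (stereoisomer mixture at C2 and C6)
Conditions: NBS (1.05 equiv), NaHCO3, NaOAc, THF/H2O (4:1), 0 °C
Reagents that add atoms: water, O
Why: Achmatowicz oxidative ring expansion of a 2-furyl carbinol; the electron-rich furan reacts ahead of the 1,1-disubstituted alkene, and the two new centres disappear again in step 9.

Step 8
Reactants: 12 2-{(3R)-2,6-dimethyl-3-[(triethylsilyl)oxy]hept-6-en-3-yl}-6-hydroxy-5-methyl-2H-pyran-3(6H)-one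
Product: 13 6-acetoxy-2-{(3R)-2,6-dimethyl-3-[(triethylsilyl)oxy]hept-6-en-3-yl}-5-methyl-2H-pyran-3(6H)-one (stereoisomer mixture)
Conditions: Ac2O, pyridine, DMAP (cat.), CH2Cl2, 0 °C
Reagents that add atoms: acetic anhydride, CC(=O)OC(C)=O
Why: DMAP-catalysed acylation turns the anomeric hydroxyl into the leaving group needed for ylide formation; the tertiary silyl ether keeps the C4 oxygen from trapping the anomeric carbon as a bicyclic ketal.

Step 9
Reactants: 13 6-acetoxy-2-{(3R)-2,6-dimethyl-3-[(triethylsilyl)oxy]hept-6-en-3-yl}-5-methyl-2H-pyran-3(6H)-one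
Product: 15 5α,9α-epoxy-4β-[(triethylsilyl)oxy]dauc-7-en-6-one (oxygen bridge C5–O–C9 on the α-face), via 3-oxidopyrylium ylide 14 (not isolated)
Conditions: DBU (1.5 equiv), MeCN (0.01 M), 60 °C
Reagents that add atoms: none
Why: DBU removes the C2–H of the acetoxypyranone and acetate leaves, giving 3-oxidopyrylium 14, whose C2 and C6 termini add suprafacially across the tethered alkene in a thermally allowed [5+2] (4π + 2π) cycloaddition; the closest known reaction type is the intramolecular oxidopyrylium–alkene cycloaddition of Achmatowicz-derived acetoxypyranones. The cyclopentane (C1–C5) closes through the three-atom tether in the fused, tether-exo mode, and the seven-membered carbocycle closes as the carbocyclic ring of the 8-oxabicyclo[3.2.1]octenone, the terminal CH2 (C10) bonding to C9 and the substituted alkene carbon (C1) to C5. The quaternary centre C1 is controlled by C4 through the tether conformation: the isopropyl group should sit beside the ring oxygen and the silyloxy group beside the C6 oxide, which avoids allylic strain with the oxide oxygen and a 1,3-syn clash of isopropyl with the alkene methyl, so the C1 methyl ends up cis to the silyloxy group. C5 and C9 follow from C1 because the oxygen bridge must be cis to C10, which places the bridging oxygen exactly where H-5 of the target will be (trans ring fusion already encoded). The step needs diastereofacial selectivity, secured by the C4 stereocentre as described, and cyclisation ahead of ylide dimerisation, secured by the hindered C2 substituent and high dilution; regiochemistry is fixed by the tether length.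

Step 10
Reactants: 15 5α,9α-epoxy-4β-[(triethylsilyl)oxy]dauc-7-en-6-one
Product: 16 9α-hydroxy-4β-[(triethylsilyl)oxy]dauc-7-en-6-one (5α-H, trans-fused)
Conditions: SmI2 (2.5 equiv), MeOH (10 equiv), THF, −78 °C
Reagents that add atoms: none
Why: SmI2 reduction of an α-alkoxy ketone (the C6 ketyl expels the adjacent C5–O bond, relieving the strain of the oxabicycle) gives a samarium enolate that should be protonated at C5 on the α-face, the face just vacated by the oxygen and opposite to the C1 methyl and the C4 silyloxy group, which sets C5–H trans to the angular methyl.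

Step 11
Reactants: 16 9α-hydroxy-4β-[(triethylsilyl)oxy]dauc-7-en-6-one
Product: 17 9α-acetoxy-4β-[(triethylsilyl)oxy]dauc-7-en-6-one
Conditions: Ac2O, pyridine, DMAP (cat.), CH2Cl2, 0 °C → rt
Reagents that add atoms: acetic anhydride, CC(=O)OC(C)=O
Why: DMAP-catalysed acetylation of the secondary allylic alcohol turns the γ-oxygen into a leaving group; the tertiary silyl ether is inert and no stereocentre is touched.

Step 12
Reactants: 17 9α-acetoxy-4β-[(triethylsilyl)oxy]dauc-7-en-6-one
Product: 18 4β-[(triethylsilyl)oxy]dauc-8-en-6-one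
Conditions: SmI2 (2.5 equiv), MeOH (5 equiv), THF, −78 °C; sat. aq NH4Cl at −78 °C
Reagents that add atoms: none
Why: SmI2 reduction of a γ-acetoxy enone (vinylogous reductive elimination) expels acetate from C9 to give the C6–C7/C8–C9 dienolate, whose kinetic protonation at the α-carbon C7 gives the β,γ-unsaturated ketone with the alkene at C8=C9; C5 is not part of this enolate and keeps its configuration.

Step 13
Reactants: 18 4β-[(triethylsilyl)oxy]dauc-8-en-6-one
Product: 19 4β-hydroxydauc-8-en-6-one
Conditions: HF·pyridine, pyridine, THF, 0 °C → rt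
Reagents that add atoms: none
Why: Fluoride cleavage of the tertiary silyl ether under buffered, non-basic conditions avoids retro-aldol cleavage of the β-hydroxy ketone and conjugation of the alkene.

Step 14
Reactants: 19 4β-hydroxydauc-8-en-6-one
Product: 20 (3R,3aS,4S,8aR)-6,8a-dimethyl-3-(propan-2-yl)-1,2,3,3a,4,5,8,8a-octahydroazulene-3,4-diol (dauc-8-ene-4β,6α-diol)
Conditions: Me4NBH(OAc)3 (5 equiv), MeCN/AcOH (1:1), −30 °C
Reagents that add atoms: none
Why: Evans–Saksena hydroxyl-directed reduction: the C4 alkoxy(diacetoxy)borohydride delivers hydride intramolecularly to the β-face of the C6 carbonyl through a six-membered transition state, setting the 6α (equatorial) hydroxyl anti to the C4 hydroxyl.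

Step 15
Reactants: 20 dauc-8-ene-4β,6α-diol; 21 2,2-dimethyl-4H-1,3-benzodioxin-4-one (salicylic acid acetonide)
Product: 22 [(3R,3aS,4S,8aR)-3-hydroxy-6,8a-dimethyl-3-(propan-2-yl)-1,2,3,3a,4,5,8,8a-octahydroazulen-4-yl] 2-hydroxybenzoate (CNP0379621.1)
Conditions: NaN(SiMe3)2 (1.1 equiv), THF, 0 °C; then 21, 0 °C → rt; sat. aq NH4Cl
Reagents that add atoms: none
Why: Alkoxide opening of the salicylic acid acetonide (attack at the lactone carbonyl, loss of acetone) gives the salicylate with its free phenol in one step; the secondary C6 alkoxide reacts while the hindered tertiary C4 hydroxyl does not, and no stereocentre is touched.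

**Compound list**

1 | prop-2-yn-1-ol | C#CCO | starting material
2 | isopropylmagnesium chloride | CC(C)[Mg]Cl | starting material
3 | 3-methyl-2-methylidenebutan-1-ol | CC(C)C(=C)CO | intermediate
4 | [(2R)-2-(propan-2-yl)oxiran-2-yl]methanol | C1[C@@](O1)(C(C)C)CO | intermediate
5 | 2-methylallylmagnesium chloride | CC(=C)C[Mg]Cl | starting material
6 | (2R)-5-methyl-2-(propan-2-yl)hex-5-ene-1,2-diol | C=C(C)CC[C@@](O)(C(C)C)CO | intermediate
7 | (2R)-5-methyl-2-(propan-2-yl)-1,2-bis[(triethylsilyl)oxy]hex-5-ene | C=C(C)CC[C@@](O[Si](CC)(CC)CC)(C(C)C)CO[Si](CC)(CC)CC | intermediate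
8 | (2R)-5-methyl-2-(propan-2-yl)-2-[(triethylsilyl)oxy]hex-5-enal | C=C(C)CC[C@@](O[Si](CC)(CC)CC)(C(C)C)C=O | intermediate
9 | 3-methylfuran | Cc1ccoc1 | starting material
10 | 4-methylfuran-2-yllithium (not isolated) | Cc1coc([Li])c1 | intermediate
11 | (2R)-5-methyl-1-(4-methylfuran-2-yl)-2-(propan-2-yl)-2-[(triethylsilyl)oxy]hex-5-en-1-ol, C1 epimer mixture | C=C(C)CC[C@@](O[Si](CC)(CC)CC)(C(C)C)C(O)c1cc(C)co1 | intermediate
12 | 2-{(3R)-2,6-dimethyl-3-[(triethylsilyl)oxy]hept-6-en-3-yl}-6-hydroxy-5-methyl-2H-pyran-3(6H)-one, mixture at C2 and C6 | C=C(C)CC[C@@](O[Si](CC)(CC)CC)(C(C)C)C1OC(O)C(C)=CC1=O | intermediate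
13 | 6-acetoxy-2-{(3R)-2,6-dimethyl-3-[(triethylsilyl)oxy]hept-6-en-3-yl}-5-methyl-2H-pyran-3(6H)-one, mixture at C2 and C6 | C=C(C)CC[C@@](O[Si](CC)(CC)CC)(C(C)C)C1OC(OC(C)=O)C(C)=CC1=O | intermediate
14 | 2-{(3R)-2,6-dimethyl-3-[(triethylsilyl)oxy]hept-6-en-3-yl}-5-methylpyrylium-3-olate (not isolated) | C=C(C)CC[C@@](O[Si](CC)(CC)CC)(C(C)C)c1[o+]cc(C)cc1[O-] | intermediate
15 | 5α,9α-epoxy-4β-[(triethylsilyl)oxy]dauc-7-en-6-one (C1 methyl β, oxygen bridge α) | CC=1[C@@H]2C[C@@]3(C)CC[C@@](O[Si](CC)(CC)CC)(C(C)C)[C@]3(O2)C(=O)C=1 | intermediate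
16 | 9α-hydroxy-4β-[(triethylsilyl)oxy]dauc-7-en-6-one (5α-H) | CC=1[C@@H](O)C[C@@]2(C)CC[C@@](O[Si](CC)(CC)CC)(C(C)C)[C@@H]2C(=O)C=1 | intermediate
17 | 9α-acetoxy-4β-[(triethylsilyl)oxy]dauc-7-en-6-one | CC=1[C@@H](OC(C)=O)C[C@@]2(C)CC[C@@](O[Si](CC)(CC)CC)(C(C)C)[C@@H]2C(=O)C=1 | intermediate
18 | 4β-[(triethylsilyl)oxy]dauc-8-en-6-one | CC1=CC[C@@]2(C)CC[C@@](O[Si](CC)(CC)CC)(C(C)C)[C@@H]2C(=O)C1 | intermediate
19 | 4β-hydroxydauc-8-en-6-one | CC1=CC[C@@]2(C)CC[C@@](O)(C(C)C)[C@@H]2C(=O)C1 | intermediate
20 | (3R,3aS,4S,8aR)-6,8a-dimethyl-3-(propan-2-yl)-1,2,3,3a,4,5,8,8a-octahydroazulene-3,4-diol | CC1=CC[C@@]2(C)CC[C@@](O)(C(C)C)[C@@H]2[C@@H](O)C1 | intermediate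
21 | 2,2-dimethyl-4H-1,3-benzodioxin-4-one | CC1(C)OC(=O)c2ccccc2O1 | starting material
22 | [(3R,3aS,4S,8aR)-3-hydroxy-6,8a-dimethyl-3-(propan-2-yl)-1,2,3,3a,4,5,8,8a-octahydroazulen-4-yl] 2-hydroxybenzoate | CC1=CC[C@@]2(C)CC[C@@](O)(C(C)C)[C@@H]2[C@@H](OC(=O)c2ccccc2O)C1 | target

**Step count and risks**

Total step count: 15. Longest linear sequence: 15 steps (1 → 22).

Steps most likely to fail:

1. Step 9. The bond between the two fully substituted carbons C5 and C1, next to the quaternary silyloxy carbon C4, may form too slowly, so that the ylide dimerises or decomposes, or the alkene may add to the other face of the pyrylium. The fallback makes the tether carbon secondary and brings in the isopropyl group after the cycloaddition; it sets out from 5 and 9 (with commercial (S)-glycidol) and comes back at 15. (S)-Glycidol would be opened with 5 and CuI to (2R)-5-methylhex-5-ene-1,2-diol F1, silylated with Et3SiOTf to (2R)-5-methyl-1,2-bis[(triethylsilyl)oxy]hex-5-ene F2, and oxidised under Swern conditions to (2R)-5-methyl-2-[(triethylsilyl)oxy]hex-5-enal F3. Addition of 10 would give (2R)-5-methyl-1-(4-methylfuran-2-yl)-2-[(triethylsilyl)oxy]hex-5-en-1-ol F4, NBS in aqueous THF the hydroxypyranone 6-hydroxy-5-methyl-2-{(1R)-4-methyl-1-[(triethylsilyl)oxy]pent-4-en-1-yl}-2H-pyran-3(6H)-one F5, and Ac2O its acetate 6-acetoxy-5-methyl-2-{(1R)-4-methyl-1-[(triethylsilyl)oxy]pent-4-en-1-yl}-2H-pyran-3(6H)-one F6. DBU would then give, through 5-methyl-2-{(1R)-4-methyl-1-[(triethylsilyl)oxy]pent-4-en-1-yl}pyrylium-3-olate F7, the less crowded cycloadduct 5α,9α-epoxy-4α-[(triethylsilyl)oxy]-11,12,13-trinordauc-7-en-6-one F8, the single tether substituent lying beside the ring oxygen. HF·pyridine would free 5α,9α-epoxy-4α-hydroxy-11,12,13-trinordauc-7-en-6-one F9, and Dess–Martin periodinane would give 5α,9α-epoxy-11,12,13-trinordauc-7-ene-4,6-dione F10, which cannot enolise between the carbonyls because C5 is quaternary. iPrMgCl with CeCl3 at −78 °C should add to the more electrophilic cyclopentanone carbonyl from the α-face, beside the small bridging oxygen and away from C6 and the angular methyl, to give 5α,9α-epoxy-4β-hydroxydauc-7-en-6-one F11, and Et3SiOTf with 2,6-lutidine would return 15.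

2. Step 10. Protonation of the samarium enolate at C5 from the β-face would give the cis ring fusion, which cannot be corrected later without moving the C8=C9 double bond into conjugation. The fallback sets C5 under thermodynamic control and replaces the acetate route to the alkene; it sets out from 16 (whatever its C5 epimer ratio) and comes back at 18. Dess–Martin oxidation of the C9 hydroxyl would give 4β-[(triethylsilyl)oxy]dauc-7-ene-6,9-dione F12, in which C5–H can be equilibrated with DBU to the trans-fused epimer. Condensation of the less hindered C9 carbonyl with tosylhydrazine would give the 9-(4-methylbenzenesulfonyl)hydrazone of 4β-[(triethylsilyl)oxy]dauc-7-ene-6,9-dione F13. Catecholborane followed by NaOAc (Kabalka reductive transposition) would give the allylic diazene 9-diazenyl-4β-[(triethylsilyl)oxy]dauc-7-en-6-one F14, which loses dinitrogen in a retro-ene step that puts hydrogen on C7 and the double bond at C8=C9, giving 18.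

3. Step 14. Hydride may be delivered to the α-face (giving the 6β-alcohol), or the free β-hydroxy ketone may suffer retro-aldol cleavage or alkene conjugation before it is reduced. The fallback gives up hydroxyl direction for thermodynamic control and reverses the order of reduction and desilylation; it sets out from 18 and comes back at 20. Electron-transfer reduction of the silyl ether 18 with SmI2, H2O and Et3N in THF should favour the more stable equatorial alcohol 4β-[(triethylsilyl)oxy]dauc-8-en-6α-ol F15, as in dissolving-metal reductions, and HF·pyridine would then give 20 without the β-hydroxy ketone ever being formed.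

**Further compounds**

F1 | step 9 | (2R)-5-methylhex-5-ene-1,2-diol | C=C(C)CC[C@@H](O)CO
F2 | step 9 | (2R)-5-methyl-1,2-bis[(triethylsilyl)oxy]hex-5-ene | C=C(C)CC[C@@H](O[Si](CC)(CC)CC)CO[Si](CC)(CC)CC
F3 | step 9 | (2R)-5-methyl-2-[(triethylsilyl)oxy]hex-5-enal | C=C(C)CC[C@@H](O[Si](CC)(CC)CC)C=O
F4 | step 9 | (2R)-5-methyl-1-(4-methylfuran-2-yl)-2-[(triethylsilyl)oxy]hex-5-en-1-ol, C1 epimer mixture | C=C(C)CC[C@@H](O[Si](CC)(CC)CC)C(O)c1cc(C)co1
F5 | step 9 | 6-hydroxy-5-methyl-2-{(1R)-4-methyl-1-[(triethylsilyl)oxy]pent-4-en-1-yl}-2H-pyran-3(6H)-one | C=C(C)CC[C@@H](O[Si](CC)(CC)CC)C1OC(O)C(C)=CC1=O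
F6 | step 9 | 6-acetoxy-5-methyl-2-{(1R)-4-methyl-1-[(triethylsilyl)oxy]pent-4-en-1-yl}-2H-pyran-3(6H)-one | C=C(C)CC[C@@H](O[Si](CC)(CC)CC)C1OC(OC(C)=O)C(C)=CC1=O
F7 | step 9 | 5-methyl-2-{(1R)-4-methyl-1-[(triethylsilyl)oxy]pent-4-en-1-yl}pyrylium-3-olate | C=C(C)CC[C@@H](O[Si](CC)(CC)CC)c1[o+]cc(C)cc1[O-]
F8 | step 9 | 5α,9α-epoxy-4α-[(triethylsilyl)oxy]-11,12,13-trinordauc-7-en-6-one | CC=1[C@@H]2C[C@@]3(C)CC[C@@H](O[Si](CC)(CC)CC)[C@]3(O2)C(=O)C=1
F9 | step 9 | 5α,9α-epoxy-4α-hydroxy-11,12,13-trinordauc-7-en-6-one | CC=1[C@@H]2C[C@@]3(C)CC[C@@H](O)[C@]3(O2)C(=O)C=1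
F10 | step 9 | 5α,9α-epoxy-11,12,13-trinordauc-7-ene-4,6-dione | CC=1[C@@H]2C[C@@]3(C)CCC(=O)[C@]3(O2)C(=O)C=1
F11 | step 9 | 5α,9α-epoxy-4β-hydroxydauc-7-en-6-one | CC=1[C@@H]2C[C@@]3(C)CC[C@@](O)(C(C)C)[C@]3(O2)C(=O)C=1
F12 | step 10 | 4β-[(triethylsilyl)oxy]dauc-7-ene-6,9-dione (trans-fused, 5α-H) | CC=1C(=O)C[C@@]2(C)CC[C@@](O[Si](CC)(CC)CC)(C(C)C)[C@@H]2C(=O)C=1
F13 | step 10 | 9-(4-methylbenzenesulfonyl)hydrazone of 4β-[(triethylsilyl)oxy]dauc-7-ene-6,9-dione | CC=1C(=NNS(=O)(=O)c3ccc(C)cc3)C[C@@]2(C)CC[C@@](O[Si](CC)(CC)CC)(C(C)C)[C@@H]2C(=O)C=1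
F14 | step 10 | 9-diazenyl-4β-[(triethylsilyl)oxy]dauc-7-en-6-one | CC=1C(N=N)C[C@@]2(C)CC[C@@](O[Si](CC)(CC)CC)(C(C)C)[C@@H]2C(=O)C=1
F15 | step 14 | 4β-[(triethylsilyl)oxy]dauc-8-en-6α-ol | CC1=CC[C@@]2(C)CC[C@@](O[Si](CC)(CC)CC)(C(C)C)[C@@H]2[C@@H](O)C1
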